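**Retrosynthetic overview**
1. Target 16 ⇒ acyl trione 13 by a late gem-diprenylation at the one free carbon of ring A.
2. Ring A (the trione) is not brought in as an acylphloroglucinol. It is closed last (13 ⇐ 12) by Claisen attack of an acetyl carbanion on a bridged γ-lactone, which passes the C7'–O configuration on to the spiro carbon.
3. Lactone acid 9 ⇐ Meldrum's acid derivative 8 by the key step: Mn(OAc)3 oxidative radical 6-endo cyclisation with lactone termination (ring B, C7' and the spiro carbon in one operation).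
4. 8 ⇐ keto aldehyde 4 by proline aldol (ring C, C3' and C3a') and reductive Knoevenagel; 4 ⇐ (S)-limonene (source of C7a').
5. Ring order: C (cyclopentane), then B (cyclohexane with lactone bridge), then A (trione).

Assumption: (S)-(−)-limonene of high enantiomeric purity is commercial; the bicyclic part is numbered as an indane (C3'/C7' carbinol carbons, C3a'/C7a' ring-fusion carbons, C5' spiro carbon; unprimed in the non-spiro intermediates).

**Step 1**
Reactants: 1 (S)-(−)-limonene
Product: 2 (4S)-limonene 1,2-oxide (cis/trans epoxide mixture)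
Conditions: mCPBA (1.05 equiv), CH2Cl2, 0 °C
Reagents that add atoms: mCPBA, 3-chloroperoxybenzoic acid (OOC(=O)c1cccc(Cl)c1)
Why: Prilezhaev epoxidation picks the electron-richer trisubstituted ring alkene over the isopropenyl group, the two new epoxide centres are erased in step 2 and the (S) centre is untouched.

**Step 2**
Reactants: 2 (4S)-limonene 1,2-oxide
Product: 4 (3S)-6-oxo-3-(prop-1-en-2-yl)heptanal, via diol 3 (not isolated)
Conditions: H5IO6 (1.2 equiv), THF/H2O, 0 to 23 °C
Reagents that add atoms: water (O)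
Why: Acidic epoxide hydrolysis followed by Malaprade glycol cleavage opens the ring to the keto aldehyde without touching the isopropenyl group or the non-enolisable (S) centre.

**Step 3**
Reactants: 4 (3S)-6-oxo-3-(prop-1-en-2-yl)heptanal; 5 Meldrum's acid
Product: 8 5-{[(1R,2S,5S)-2-hydroxy-2-methyl-5-(prop-1-en-2-yl)cyclopentyl]methyl}-2,2-dimethyl-1,3-dioxane-4,6-dione, via aldol adduct 6 (not isolated), via alkylidene 7 (not isolated)
Conditions: D-proline (20 mol %), CH2Cl2, 23 °C; then 5, Hantzsch ester, 23 °C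
Reagents that add atoms: Meldrum's acid 5 (CC1(C)OC(=O)CC(=O)O1)
Why: Proline enamine catalysis gives a 5-enolexo intramolecular aldol addition in which the Houk–List transition state (D-proline chosen as the matched catalyst by that model) puts the formyl-bearing carbon trans to the isopropenyl group and the hydrogen-bonded ketone oxygen cis to the formyl group, setting C1 (R) and C2 (S), and the same catalyst then drives Knoevenagel condensation with Meldrum's acid and Hantzsch-ester transfer hydrogenation of the alkylidene (organocatalytic reductive alkylation) so that the dehydration-prone aldol is never isolated.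

**Step 4**
Reactants: 8 Meldrum's acid derivative
Product: 9 (3S,3aR,5R,7R,7aS)-3,7-dihydroxy-3,7-dimethyloctahydro-1H-indene-5,5-dicarboxylic acid 5,7-lactone
Conditions: Mn(OAc)3·2H2O (2.2 equiv), AcOH, 40 °C, argon
Reagents that add atoms: water (O)
Why: Proposed new method: trivalent manganese oxidises the enolised Meldrum's acid to an electrophilic malonyl-type radical that adds 6-endo to the CH2 terminus of the 1,1-disubstituted alkene (5-exo would need a quaternary centre in a trans-fused bicyclo[3.3.0] system), a second equivalent oxidises the tertiary radical to the C7 cation, and only the dioxanedione carbonyl that is axial on the new chair (cis-1,3 to the cation, on the face anti to H-7a) can close the γ-lactone, water then hydrolysing the dioxocarbenium ion with loss of acetone, which fixes C7 (R) and makes the two carboxyl carbons on C5 distinct (axial lactone, equatorial CO2H), the closest known reaction type being the Mn(OAc)3-based oxidative free-radical cyclisation of unsaturated malonates and β-keto esters with lactone termination.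

**Step 5**
Reactants: 9 lactone acid; 10 6-methylheptane-2,4-dione
Product: 12 (3S,3aR,5R,7R,7aS)-5-(2-acetyl-5-methyl-3-oxohexanoyl)-3,7-dihydroxy-3,7-dimethyloctahydro-1H-indene-5-carboxylic acid 5,7-lactone, via acyl imidazolide 11 (not isolated)
Conditions: CDI (1.05 equiv), THF, 23 °C; then 10, MgCl2, Et3N, MeCN, 23 to 45 °C
Reagents that add atoms: 6-methylheptane-2,4-dione 10 (CC(C)CC(=O)CC(C)=O); 1,1'-carbonyldiimidazole (O=C(n1ccnc1)n1ccnc1)
Why: The acid is activated as the acyl imidazolide under neutral conditions that spare the tertiary alcohol and the lactone (the imidazolyl group is carried only by 11 and leaves again as imidazole), and magnesium-mediated soft enolisation gives C-acylation at the central carbon of the β-diketone (Masamune/Rathke-type Claisen acylation), so the future acyl-bearing ring carbon is bonded unambiguously to the equatorial carboxyl carbon.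

**Step 6**
Reactants: 12 lactone triacylmethane
Product: 13 (1S,3'S,3a'R,7'R,7a'S)-3',4,7'-trihydroxy-3',7'-dimethyl-3-(3-methylbutanoyl)octahydrospiro[cyclohex-3-ene-1,5'-indene]-2,6-dione
Conditions: LiN(iPr)2 (5 equiv), THF, −78 to 0 °C; then 1 M HCl
Reagents that add atoms: none
Why: After the enol and alcohol protons are removed, lithium diisopropylamide forms the acetyl-methyl carbanion (less hindered and kinetically more acidic than the isobutyl-flanked methylene), which attacks the strained lactone carbonyl in a 6-exo intramolecular Claisen (Dieckmann-type, polyketide-like) cyclisation that closes ring A, frees the C7' alkoxide with retention and so turns the lactone geometry into the spiro configuration (the ring carbonyl next to the CH2 is axial and syn to O-7'), deprotonation of the product making it irreversible.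

**Step 7**
Reactants: 13 spiro acyl trione; 14 prenyl bromide
Product: 16 (1S,3'S,3a'R,7'R,7a'S)-3',4,7'-trihydroxy-3',7'-dimethyl-3-(3-methylbutanoyl)-5,5-bis(3-methylbut-2-en-1-yl)octahydrospiro[cyclohex-3-ene-1,5'-indene]-2,6-dione (CNP0198642.4), via monoprenyl trione 15 (not isolated)
Conditions: 14 (2.5 equiv), aq. KOH, 0 °C; then 1 M HCl
Reagents that add atoms: prenyl bromide 14 (CC(C)=CCBr)
Why: In cold aqueous base the only remaining ring C–H carbon (C5, between two carbonyls) of the enolised acyl trione is C-alkylated twice (lupulone-type gem-diprenylation of a vinylogous acid), the protic medium favouring C- over O-alkylation, the tertiary alcohols staying inert and no stereocentre being made or disturbed.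

**Compound list**
1 | (S)-(−)-limonene, (4S)-1-methyl-4-(prop-1-en-2-yl)cyclohex-1-ene | C=C(C)[C@H]1CCC(C)=CC1 | starting material
2 | (4S)-1-methyl-4-(prop-1-en-2-yl)-7-oxabicyclo[4.1.0]heptane (limonene 1,2-oxide, cis/trans mixture at the epoxide) | C=C(C)[C@H]1CCC2(C)OC2C1 | intermediate
3 | (4S)-1-methyl-4-(prop-1-en-2-yl)cyclohexane-1,2-diol | C=C(C)[C@H]1CCC(C)(O)C(O)C1 | intermediate (not isolated)
4 | (3S)-6-oxo-3-(prop-1-en-2-yl)heptanal | C=C(C)[C@H](CC=O)CCC(C)=O | intermediate
5 | Meldrum's acid, 2,2-dimethyl-1,3-dioxane-4,6-dione | CC1(C)OC(=O)CC(=O)O1 | starting material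
6 | (1R,2S,5S)-2-hydroxy-2-methyl-5-(prop-1-en-2-yl)cyclopentane-1-carbaldehyde (OH cis to CHO, CHO trans to isopropenyl) | O=C[C@@H]1[C@H](CC[C@]1(C)O)C(C)=C | intermediate (not isolated)
7 | 5-{[(1R,2S,5S)-2-hydroxy-2-methyl-5-(prop-1-en-2-yl)cyclopentyl]methylidene}-2,2-dimethyl-1,3-dioxane-4,6-dione | CC1(C)OC(=O)C(=C[C@@H]2[C@H](CC[C@]2(C)O)C(C)=C)C(=O)O1 | intermediate (not isolated)
8 | 5-{[(1R,2S,5S)-2-hydroxy-2-methyl-5-(prop-1-en-2-yl)cyclopentyl]methyl}-2,2-dimethyl-1,3-dioxane-4,6-dione | CC1(C)OC(=O)C(C[C@@H]2[C@H](CC[C@]2(C)O)C(C)=C)C(=O)O1 | intermediate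
9 | (3S,3aR,5R,7R,7aS)-3,7-dihydroxy-3,7-dimethyloctahydro-1H-indene-5,5-dicarboxylic acid 5,7-lactone (trans-fused; axial carboxyl lactonised on O-7, equatorial CO2H free) | O=C1[C@@]2(C[C@@H]3[C@H](CC[C@]3(C)O)[C@](C)(O1)C2)C(=O)O | intermediate
10 | 6-methylheptane-2,4-dione | CC(C)CC(=O)CC(C)=O | starting material
11 | acyl imidazolide of 9 (free CO2H replaced by C(=O)-imidazol-1-yl) | O=C1[C@@]2(C[C@@H]3[C@H](CC[C@]3(C)O)[C@](C)(O1)C2)C(=O)n1ccnc1 | intermediate (not isolated)
12 | (3S,3aR,5R,7R,7aS)-5-(2-acetyl-5-methyl-3-oxohexanoyl)-3,7-dihydroxy-3,7-dimethyloctahydro-1H-indene-5-carboxylic acid 5,7-lactone | O=C1[C@@]2(C[C@@H]3[C@H](CC[C@]3(C)O)[C@](C)(O1)C2)C(=O)C(C(C)=O)C(=O)CC(C)C | intermediate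
13 | (1S,3'S,3a'R,7'R,7a'S)-3',4,7'-trihydroxy-3',7'-dimethyl-3-(3-methylbutanoyl)octahydrospiro[cyclohex-3-ene-1,5'-indene]-2,6-dione | C1C(=O)[C@@]2(C[C@@H]3[C@H](CC[C@]3(C)O)[C@](C)(O)C2)C(=O)C(C(=O)CC(C)C)=C1O | intermediate
14 | prenyl bromide, 1-bromo-3-methylbut-2-ene | CC(C)=CCBr | starting material
15 | 5-(3-methylbut-2-en-1-yl) derivative of 13 (both C5 epimers) | CC(C)=CCC1C(=O)[C@@]2(C[C@@H]3[C@H](CC[C@]3(C)O)[C@](C)(O)C2)C(=O)C(C(=O)CC(C)C)=C1O | intermediate (not isolated)
16 | (1S,3'S,3a'R,7'R,7a'S)-3',4,7'-trihydroxy-3',7'-dimethyl-3-(3-methylbutanoyl)-5,5-bis(3-methylbut-2-en-1-yl)octahydrospiro[cyclohex-3-ene-1,5'-indene]-2,6-dione | CC(C)=CCC1(CC=C(C)C)C(=O)[C@@]2(C[C@@H]3[C@H](CC[C@]3(C)O)[C@](C)(O)C2)C(=O)C(C(=O)CC(C)C)=C1O | target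

**Totals**
Total step count: 7. Longest linear sequence: 7 steps (1 to 16); 5, 10 and 14 are bought.

**Three steps most likely to fail**

Step 3 (diastereocontrol of the aldol and dehydration of 6). The fallback sets out from 4 and comes back at 6. Compound 4 is taken to the enal by aldol condensation (piperidine, AcOH, toluene, reflux), giving (5R)-2-methyl-5-(prop-1-en-2-yl)cyclopent-1-ene-1-carbaldehyde F1. Weitz–Scheffer epoxidation (H2O2, NaOH, MeOH, 0 °C) closes the epoxide anti to the isopropenyl group and gives (1R,2R,5S)-5-methyl-2-(prop-1-en-2-yl)-6-oxabicyclo[3.1.0]hexane-1-carbaldehyde F2. Reductive cleavage of the Cα–O bond with Cp2TiCl (from Cp2TiCl2 and Zn, THF, −20 °C; trivalent titanium) and protonation gives 6, whose epimerisable α-centre settles trans to the isopropenyl group. Isolated 6 is then taken through the Meldrum's acid/Hantzsch ester half of step 3 to 8. Here the carbinol centre comes from the epoxide face, not from the aldol transition state.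

Step 4 (radical regiochemistry, oxidation of the tertiary radical, stability of the Meldrum's acid). The fallback is ionic; it sets out from 4 and comes back at 9. Ene-type allylic chlorination of 4 (NCS, PhSeCl cat., CH2Cl2, 23 °C) gives (3S)-3-(3-chloroprop-1-en-2-yl)-6-oxoheptanal F3. The step 3 protocol then gives (1R,2S,5S)-5-(3-chloroprop-1-en-2-yl)-2-hydroxy-2-methylcyclopentane-1-carbaldehyde F4, its Meldrum's acid alkylidene F5 and the reduced chloroallyl Meldrum's acid F6. K2CO3 in MeCN closes ring B by intramolecular C-alkylation to give (3'S,3a'R,7a'S)-3'-hydroxy-2,2,3'-trimethyl-7'-methylideneoctahydrospiro[1,3-dioxane-5,5'-indene]-4,6-dione F7. TFA/H2O in CH2Cl2 at 0 °C protonates the exocyclic alkene and the axial carbonyl traps the C7 cation with loss of acetone, giving 9 with the same stereochemical logic as step 4.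

Step 6 (competition between the two terminal carbanions; a hindered lactone carbonyl). The fallback reverses the order of the two ring A bonds; it sets out from 9 and comes back at 13. TMSCHN2 (MeOH/toluene, 0 °C) gives the lactone methyl ester F8. The dianion of 10 (LiN(iPr)2, 2 equiv per dione, THF, −78 to 0 °C) opens the more electrophilic lactone carbonyl with its terminal carbanion and gives the open-chain methyl (3S,3aR,5S,7R,7aS)-3,7-dihydroxy-3,7-dimethyl-5-(7-methyl-3,5-dioxooctanoyl)octahydro-1H-indene-5-carboxylate F9. NaOMe in MeOH at 50 °C then closes ring A by Claisen attack of the central diketone carbon on the methyl ester (the only six-membered option) to give 13.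

**Further compounds**
F1 | step 3 | (5R)-2-methyl-5-(prop-1-en-2-yl)cyclopent-1-ene-1-carbaldehyde | O=CC1=C(C)CC[C@@H]1C(C)=C
F2 | step 3 | (1R,2R,5S)-5-methyl-2-(prop-1-en-2-yl)-6-oxabicyclo[3.1.0]hexane-1-carbaldehyde | O=C[C@]12O[C@@]1(C)CC[C@@H]2C(C)=C
F3 | step 4 | (3S)-3-(3-chloroprop-1-en-2-yl)-6-oxoheptanal | C=C(CCl)[C@H](CC=O)CCC(C)=O
F4 | step 4 | (1R,2S,5S)-5-(3-chloroprop-1-en-2-yl)-2-hydroxy-2-methylcyclopentane-1-carbaldehyde | O=C[C@@H]1[C@H](CC[C@]1(C)O)C(=C)CCl
F5 | step 4 | 5-{[(1R,2S,5S)-5-(3-chloroprop-1-en-2-yl)-2-hydroxy-2-methylcyclopentyl]methylidene}-2,2-dimethyl-1,3-dioxane-4,6-dione | CC1(C)OC(=O)C(=C[C@@H]2[C@H](CC[C@]2(C)O)C(=C)CCl)C(=O)O1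
F6 | step 4 | 5-{[(1R,2S,5S)-5-(3-chloroprop-1-en-2-yl)-2-hydroxy-2-methylcyclopentyl]methyl}-2,2-dimethyl-1,3-dioxane-4,6-dione | CC1(C)OC(=O)C(C[C@@H]2[C@H](CC[C@]2(C)O)C(=C)CCl)C(=O)O1
F7 | step 4 | (3'S,3a'R,7a'S)-3'-hydroxy-2,2,3'-trimethyl-7'-methylideneoctahydrospiro[1,3-dioxane-5,5'-indene]-4,6-dione | CC1(C)OC(=O)C2(C[C@@H]3[C@H](CC[C@]3(C)O)C(=C)C2)C(=O)O1
F8 | step 6 | methyl ester of 9, methyl (3S,3aR,5R,7R,7aS)-3,7-dihydroxy-3,7-dimethyloctahydro-1H-indene-5,5-dicarboxylate 5,7-lactone | O=C1[C@@]2(C[C@@H]3[C@H](CC[C@]3(C)O)[C@](C)(O1)C2)C(=O)OC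
F9 | step 6 | methyl (3S,3aR,5S,7R,7aS)-3,7-dihydroxy-3,7-dimethyl-5-(7-methyl-3,5-dioxooctanoyl)octahydro-1H-indene-5-carboxylate | CC(C)CC(=O)CC(=O)CC(=O)[C@@]2(C[C@@H]3[C@H](CC[C@]3(C)O)[C@](C)(O)C2)C(=O)OC
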